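**Plan**

1. Retrosynthesis: the four phenols are masked as methyl ethers. The pyrrole N–CH2 bond is cut first (pyrrolide plus γ-chloropropyl amine), then the two pyrrole C3/C4–quinoline C5 bonds (twofold Suzuki–Miyaura), then the pyridine ring of the quinoline (Skraup).
2. In the azecane (N1, C2, methyl-bearing C3, C4 to C10), N1 and C6 lie 1,6 across the ten-membered ring. A temporary N1–C6 bond folds the ring into a quinolizidine, so the C4–C5 bond can be made by closing a six-membered ring.
3. Forward: (S)-2-vinylpiperidine (N1, C5 to C10) is acylated with (S)-2-methylbut-3-enoic acid (C2 to C4 and the methyl). Ring-closing metathesis closes the six-membered lactam at C4=C5. Lactam reduction, N-alkylation with the three-carbon arm and dissolving-metal cleavage of the now allylic N1–C6 bond release the ten-membered ring, which is then hydrogenated.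
4. The derived chloride alkylates 3,4-bis(7,8-dimethoxyquinolin-5-yl)pyrrole, and BBr3 frees the two catechols.
5. Stereochemistry: C3 (S) is set by auxiliary-controlled α-methylation of a dienolate. The temporary stereocenter at C6 comes from the chiral pool, is not needed for induction, and is erased when N1–C6 is cut.

Key step: step 6

Remark on the chemistry: the azecane is numbered N1, C2, C3 (methyl, S), C4 to C10 throughout. Compound 16 is unspecified at nitrogen and 17 is a mixture of ring-alkene isomers; both features disappear in the following steps.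

**Route**

Step 1
Reactants: 1 (S)-4-benzyloxazolidin-2-one; 2 (E)-but-2-enoyl chloride
Product: 4 (S)-4-benzyl-3-[(E)-but-2-enoyl]oxazolidin-2-one, via lithium (S)-4-benzyl-2-oxooxazolidin-3-ide 3 (not isolated)
Conditions: n-BuLi, THF, −78 °C; then 2, −78 to 0 °C
Reagents that add atoms: none
Why: N-acylation of the lithiated oxazolidinone by the acid chloride (imide formation) is fast at low temperature and should leave the E alkene untouched.

Step 2
Reactants: 4 (S)-4-benzyl-3-[(E)-but-2-enoyl]oxazolidin-2-one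
Product: 6 (S)-4-benzyl-3-[(S)-2-methylbut-3-enoyl]oxazolidin-2-one, via sodium (1Z)-1-[(S)-4-benzyl-2-oxooxazolidin-3-yl]buta-1,3-dien-1-olate 5 (not isolated)
Conditions: NaN(SiMe3)2, THF, −78 °C; then MeI, −78 °C
Reagents that add atoms: iodomethane, CI
Why: γ-deprotonation should give the chelated Z dienolate, which is methylated at the α-carbon on the face away from the benzyl group (Evans auxiliary alkylation in its deconjugative form), setting the later C3 as S.

Step 3
Reactants: 6 (S)-4-benzyl-3-[(S)-2-methylbut-3-enoyl]oxazolidin-2-one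
Product: 8 (S)-2-methylbut-3-enoic acid, via lithium (S)-2-methylbut-3-eneperoxoate 7 (not isolated)
Conditions: LiOH, H2O2, THF/H2O, 0 °C; then Na2SO3; then HCl to pH 2
Reagents that add atoms: hydrogen peroxide, OO
Why: hydroperoxide attacks the exocyclic imide carbonyl selectively (Evans auxiliary cleavage) at 0 °C, which should leave the α-center and the β,γ-alkene in place, and sulfite reduces the peracid to the acid.

Step 4
Reactants: 9 tert-butyl (S)-2-formylpiperidine-1-carboxylate
Product: 10 tert-butyl (S)-2-ethenylpiperidine-1-carboxylate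
Conditions: Ph3PCH3Br, KN(SiMe3)2, THF, 0 °C; then 9, −78 °C to rt
Reagents that add atoms: methyltriphenylphosphonium bromide, C[P+](c1ccccc1)(c1ccccc1)c1ccccc1.[Br-]
Why: Wittig methylenation with the non-stabilized ylide at low temperature should convert the α-amino aldehyde to the vinyl group with little epimerization, and this center is erased later in any case.

Step 5
Reactants: 10 tert-butyl (S)-2-ethenylpiperidine-1-carboxylate; 8 (S)-2-methylbut-3-enoic acid
Product: 12 (S)-1-[(S)-2-ethenylpiperidin-1-yl]-2-methylbut-3-en-1-one, via (S)-2-ethenylpiperidine hydrochloride 11 (not isolated)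
Conditions: HCl, 1,4-dioxane, rt; evaporate; then 8, EDC·HCl, HOBt, N-methylmorpholine, CH2Cl2, 0 °C to rt
Reagents that add atoms: none
Why: acidolytic Boc cleavage followed by carbodiimide/HOBt amide coupling through the active ester under weakly basic conditions should avoid ketene formation and α-epimerization of the β,γ-unsaturated acid.

Step 6
Reactants: 12 (S)-1-[(S)-2-ethenylpiperidin-1-yl]-2-methylbut-3-en-1-one
Product: 13 (3S,9aS)-3-methyl-3,6,7,8,9,9a-hexahydro-4H-quinolizin-4-one
Conditions: second-generation Grubbs catalyst RuCl2(=CHPh)(H2IMes)(PCy3) (5 mol %), 1,4-benzoquinone (10 mol %), CH2Cl2 (0.01 M), 40 °C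
Reagents that add atoms: none
Why: The ruthenium benzylidene undergoes [2+2] cycloaddition and cycloreversion with one terminal alkene of 12, the new alkylidene closes onto the second alkene through a ruthenacyclobutane, and loss of ethene drives the reaction (ring-closing olefin metathesis). The closest known reaction type is the ring-closing metathesis of N-alkenoyl 2-alkenyl piperidines and pyrrolidines to unsaturated quinolizidinones and indolizidinones. The ring closed is the six-membered 3,6-dihydropyridin-2-one, formed by joining the two vinyl CH carbons (C4 and C5 of the later azecane) as a necessarily cis endocyclic alkene, and it is a six-ring closure only because the N1–C6 bond of the piperidine holds the future ten-membered ring folded as a quinolizidine. No stereocenter is created: C3 comes from step 2 and C9a from 9, and in the rigid bicycle any C3 epimer is a diastereomer that can be removed by chromatography. The step needs cyclization over oligomerization and no ruthenium hydride migration of the alkene into conjugation with the lactam; the first should be secured by the six-membered closure between two monosubstituted alkenes held close by the tertiary amide at high dilution, the second by the mild temperature and benzoquinone as hydride scavenger. The alkene lands at C4=C5, which makes the N1–C6 bond allylic and so prepares the ring opening of step 9.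

Step 7
Reactants: 13 (3S,9aS)-3-methyl-3,6,7,8,9,9a-hexahydro-4H-quinolizin-4-one
Product: 14 (3S,9aS)-3-methyl-3,6,7,8,9,9a-hexahydro-4H-quinolizine
Conditions: LiAlH4, AlCl3 (3:1), THF, 0 °C; aqueous work-up
Reagents that add atoms: none
Why: alane is an electrophilic, weakly basic hydride that reduces tertiary lactams to amines through the iminium ion (amide reduction) and should leave the ring alkene and the α-stereocenter untouched.

Step 8
Reactants: 14 (3S,9aS)-3-methyl-3,6,7,8,9,9a-hexahydro-4H-quinolizine; 15 3-bromopropan-1-ol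
Product: 16 (3S,9aS)-5-(3-hydroxypropyl)-3-methyl-3,6,7,8,9,9a-hexahydro-4H-quinolizin-5-ium bromide
Conditions: 15 (1.5 equiv), MeCN, 80 °C
Reagents that add atoms: none
Why: Menshutkin N-alkylation of the tertiary amine by the primary bromide should give the quaternary salt, and the face of nitrogen that reacts is irrelevant because the nitrogen stereocenter is lost in step 9.

Step 9
Reactants: 16 (3S,9aS)-5-(3-hydroxypropyl)-3-methyl-3,6,7,8,9,9a-hexahydro-4H-quinolizin-5-ium bromide
Product: 17 3-[(3S)-3-methyl-1-azacyclodec-4-en-1-yl]propan-1-ol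
Conditions: Li, NH3(l)/THF, t-BuOH, −78 °C; NH4Cl quench
Reagents that add atoms: none
Why: electron transfer should cleave only the allylic N–C9a bond (Emde-type dissolving-metal reductive cleavage of an allylic quaternary ammonium salt), which opens the bicycle to the ten-membered ring; protonation at either allyl terminus gives alkene isomers (drawn as the 4-ene) that converge in step 10.

Step 10
Reactants: 17 3-[(3S)-3-methyl-1-azacyclodec-4-en-1-yl]propan-1-ol
Product: 18 3-[(3S)-3-methylazecan-1-yl]propan-1-ol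
Conditions: H2 (1 atm), PtO2 (5 mol %), EtOH, AcOH (1.1 equiv), rt
Reagents that add atoms: none
Why: heterogeneous catalytic hydrogenation over platinum, which causes little double-bond migration, should saturate the ring alkene without touching the allylic C3 center.

Step 11
Reactants: 18 3-[(3S)-3-methylazecan-1-yl]propan-1-ol
Product: 19 (3S)-1-(3-chloropropyl)-3-methylazecane hydrochloride
Conditions: SOCl2, CH2Cl2, 0 to 40 °C; evaporate
Reagents that add atoms: thionyl chloride, O=S(Cl)Cl
Why: deoxychlorination of the primary alcohol through its chlorosulfite should proceed cleanly, and isolation as the hydrochloride prevents self-alkylation of the γ-chloro amine.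

Step 12
Reactants: 20 2,3-dimethoxyaniline
Product: 22 7,8-dimethoxyquinoline, via 7,8-dimethoxy-1,2-dihydroquinoline 21 (not isolated)
Conditions: glycerol, 3-O2NC6H4SO3Na, FeSO4 (cat.), H2SO4 (70 % aq.), 135 °C
Reagents that add atoms: glycerol, OCC(O)CO
Why: Skraup quinoline synthesis: conjugate addition of the aniline to acrolein formed in the flask, cyclization at the only free ortho position, dehydration and oxidation by the nitroarene.

Step 13
Reactants: 22 7,8-dimethoxyquinoline
Product: 23 5-bromo-7,8-dimethoxyquinoline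
Conditions: NBS, MeCN, 0 °C to rt
Reagents that add atoms: N-bromosuccinimide, O=C1CCC(=O)N1Br
Why: electrophilic aromatic bromination should go to C5, the α-position of the carbocycle para to the C8 oxygen, as in 8-alkoxyquinolines.

Step 14
Reactants: 23 5-bromo-7,8-dimethoxyquinoline
Product: 24 7,8-dimethoxy-5-(4,4,5,5-tetramethyl-1,3,2-dioxaborolan-2-yl)quinoline
Conditions: B2pin2, Pd(dppf)Cl2 (5 mol %), KOAc, 1,4-dioxane, 90 °C
Reagents that add atoms: bis(pinacolato)diboron, CC1(C)OB(OC1(C)C)B1OC(C)(C)C(C)(C)O1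
Why: Miyaura borylation of the aryl bromide with the weak base KOAc tolerates the quinoline nitrogen and the ethers.

Step 15
Reactants: 25 1-(triisopropylsilyl)-1H-pyrrole
Product: 27 3,4-dibromo-1-(triisopropylsilyl)-1H-pyrrole, via 3-bromo-1-(triisopropylsilyl)-1H-pyrrole 26 (not isolated)
Conditions: NBS (2.05 equiv), THF, −78 °C to rt
Reagents that add atoms: N-bromosuccinimide, O=C1CCC(=O)N1Br
Why: the bulky N-silyl group shields C2 and C5, so electrophilic bromination should occur twice at the β-positions.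

Step 16
Reactants: 27 3,4-dibromo-1-(triisopropylsilyl)-1H-pyrrole; 24 7,8-dimethoxy-5-(4,4,5,5-tetramethyl-1,3,2-dioxaborolan-2-yl)quinoline
Product: 30 3,4-bis(7,8-dimethoxyquinolin-5-yl)-1H-pyrrole, via 5-[4-bromo-1-(triisopropylsilyl)-1H-pyrrol-3-yl]-7,8-dimethoxyquinoline 28 (not isolated), via 3,4-bis(7,8-dimethoxyquinolin-5-yl)-1-(triisopropylsilyl)-1H-pyrrole 29 (not isolated)
Conditions: 24 (2.5 equiv), Pd2(dba)3 (2.5 mol %), SPhos (10 mol %), K3PO4, toluene/H2O, 100 °C; then Bu4NF, THF, rt
Reagents that add atoms: none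
Why: twofold Suzuki–Miyaura coupling with an electron-rich biaryl phosphine suited to hindered partners, followed by fluoride N-desilylation, should give the free pyrrole.

Step 17
Reactants: 30 3,4-bis(7,8-dimethoxyquinolin-5-yl)-1H-pyrrole; 19 (3S)-1-(3-chloropropyl)-3-methylazecane hydrochloride
Product: 32 5,5'-{1-[3-((3S)-3-methylazecan-1-yl)propyl]-1H-pyrrole-3,4-diyl}bis(7,8-dimethoxyquinoline), via sodium 3,4-bis(7,8-dimethoxyquinolin-5-yl)pyrrol-1-ide 31 (not isolated)
Conditions: NaH (2.5 equiv), DMF, 0 °C; then 19, NaI (10 mol %), 60 °C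
Reagents that add atoms: none
Why: SN2 N-alkylation of the sodium pyrrolide by the γ-chloro amine should win over alkylation of the quinoline nitrogens, which are neutral and flanked by the C8 methoxy groups.

Step 18
Reactants: 32 5,5'-{1-[3-((3S)-3-methylazecan-1-yl)propyl]-1H-pyrrole-3,4-diyl}bis(7,8-dimethoxyquinoline)
Product: 34 5,5'-{1-[3-((3S)-3-methylazecan-1-yl)propyl]-1H-pyrrole-3,4-diyl}bis(quinoline-7,8-diol), via cyclic bis(bromoborate) ester 33 (not isolated)
Conditions: BBr3 (10 equiv), CH2Cl2, −78 °C to rt; then H2O/MeOH, NaHCO3 to pH 7, under argon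
Reagents that add atoms: none
Why: Lewis acid O-demethylation of aryl methyl ethers by BBr3 (bromide attack on the methyl of the oxonium complex), with excess reagent to cover the three basic nitrogens, followed by hydrolysis of the boron esters, should free both catechols without affecting C3.

**Compound list**

1 | (S)-4-benzyloxazolidin-2-one | O=C1N[C@@H](Cc2ccccc2)CO1 | starting material
2 | (E)-but-2-enoyl chloride | C/C=C/C(Cl)=O | starting material
3 | lithium (S)-4-benzyl-2-oxooxazolidin-3-ide | [Li+].O=C1[N-][C@@H](Cc2ccccc2)CO1 | intermediate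
4 | (S)-4-benzyl-3-[(E)-but-2-enoyl]oxazolidin-2-one | C/C=C/C(=O)N1C(=O)OC[C@@H]1Cc1ccccc1 | intermediate
5 | sodium (1Z)-1-[(S)-4-benzyl-2-oxooxazolidin-3-yl]buta-1,3-dien-1-olate | [Na+].C=C/C=C(\[O-])N1C(=O)OC[C@@H]1Cc1ccccc1 | intermediate
6 | (S)-4-benzyl-3-[(S)-2-methylbut-3-enoyl]oxazolidin-2-one | C=C[C@H](C)C(=O)N1C(=O)OC[C@@H]1Cc1ccccc1 | intermediate
7 | lithium (S)-2-methylbut-3-eneperoxoate | [Li+].C=C[C@H](C)C(=O)O[O-] | intermediate
8 | (S)-2-methylbut-3-enoic acid | C=C[C@H](C)C(=O)O | intermediate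
9 | tert-butyl (S)-2-formylpiperidine-1-carboxylate | O=C[C@@H]1CCCCN1C(=O)OC(C)(C)C | starting material
10 | tert-butyl (S)-2-ethenylpiperidine-1-carboxylate | C=C[C@@H]1CCCCN1C(=O)OC(C)(C)C | intermediate
11 | (S)-2-ethenylpiperidine hydrochloride | C=C[C@@H]1CCCCN1.Cl | intermediate
12 | (S)-1-[(S)-2-ethenylpiperidin-1-yl]-2-methylbut-3-en-1-one | C=C[C@H](C)C(=O)N1CCCC[C@H]1C=C | intermediate
13 | (3S,9aS)-3-methyl-3,6,7,8,9,9a-hexahydro-4H-quinolizin-4-one | C[C@H]1C=C[C@@H]2CCCCN2C1=O | intermediate
14 | (3S,9aS)-3-methyl-3,6,7,8,9,9a-hexahydro-4H-quinolizine | C[C@H]1C=C[C@@H]2CCCCN2C1 | intermediate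
15 | 3-bromopropan-1-ol | OCCCBr | starting material
16 | (3S,9aS)-5-(3-hydroxypropyl)-3-methyl-3,6,7,8,9,9a-hexahydro-4H-quinolizin-5-ium bromide (configuration at N5 not defined) | C[C@H]1C=C[C@@H]2CCCC[N+]2(CCCO)C1.[Br-] | intermediate
17 | 3-[(3S)-3-methyl-1-azacyclodec-4-en-1-yl]propan-1-ol (ring-alkene isomers, drawn as the 4-ene) | C[C@H]1C=CCCCCCN(CCCO)C1 | intermediate
18 | 3-[(3S)-3-methylazecan-1-yl]propan-1-ol | C[C@H]1CCCCCCCN(CCCO)C1 | intermediate
19 | (3S)-1-(3-chloropropyl)-3-methylazecane hydrochloride | C[C@H]1CCCCCCCN(CCCCl)C1.Cl | intermediate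
20 | 2,3-dimethoxyaniline | COc1cccc(N)c1OC | starting material
21 | 7,8-dimethoxy-1,2-dihydroquinoline | COc1ccc2C=CCNc2c1OC | intermediate
22 | 7,8-dimethoxyquinoline | COc1ccc2cccnc2c1OC | intermediate
23 | 5-bromo-7,8-dimethoxyquinoline | COc1cc(Br)c2cccnc2c1OC | intermediate
24 | 7,8-dimethoxy-5-(4,4,5,5-tetramethyl-1,3,2-dioxaborolan-2-yl)quinoline | COc1cc(B2OC(C)(C)C(C)(C)O2)c2cccnc2c1OC | intermediate
25 | 1-(triisopropylsilyl)-1H-pyrrole | CC(C)[Si](C(C)C)(C(C)C)n1cccc1 | starting material
26 | 3-bromo-1-(triisopropylsilyl)-1H-pyrrole | CC(C)[Si](C(C)C)(C(C)C)n1ccc(Br)c1 | intermediate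
27 | 3,4-dibromo-1-(triisopropylsilyl)-1H-pyrrole | CC(C)[Si](C(C)C)(C(C)C)n1cc(Br)c(Br)c1 | intermediate
28 | 5-[4-bromo-1-(triisopropylsilyl)-1H-pyrrol-3-yl]-7,8-dimethoxyquinoline | COc1cc(-c2cn([Si](C(C)C)(C(C)C)C(C)C)cc2Br)c2cccnc2c1OC | intermediate
29 | 3,4-bis(7,8-dimethoxyquinolin-5-yl)-1-(triisopropylsilyl)-1H-pyrrole | CC(C)[Si](C(C)C)(C(C)C)n1cc(-c2cc(OC)c(OC)c3ncccc23)c(-c2cc(OC)c(OC)c3ncccc23)c1 | intermediate
30 | 3,4-bis(7,8-dimethoxyquinolin-5-yl)-1H-pyrrole | COc1cc(-c2c[nH]cc2-c2cc(OC)c(OC)c3ncccc23)c2cccnc2c1OC | intermediate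
31 | sodium 3,4-bis(7,8-dimethoxyquinolin-5-yl)pyrrol-1-ide | [Na+].COc1cc(-c2c[n-]cc2-c2cc(OC)c(OC)c3ncccc23)c2cccnc2c1OC | intermediate
32 | 5,5'-{1-[3-((3S)-3-methylazecan-1-yl)propyl]-1H-pyrrole-3,4-diyl}bis(7,8-dimethoxyquinoline) | C[C@H]1CCCCCCCN(CCCn2cc(-c3cc(OC)c(OC)c4ncccc34)c(-c3cc(OC)c(OC)c4ncccc34)c2)C1 | intermediate
33 | cyclic bis(bromoborate) ester of 34 (each catechol bridged by B–Br) | C[C@H]1CCCCCCCN(CCCn2cc(-c3cc4OB(Br)Oc4c4ncccc34)c(-c3cc4OB(Br)Oc4c4ncccc34)c2)C1 | intermediate
34 | 5,5'-{1-[3-((3S)-3-methylazecan-1-yl)propyl]-1H-pyrrole-3,4-diyl}bis(quinoline-7,8-diol), CNP0141397.1 | C[C@H]1CCCCCCCN(CCCn2cc(-c3cc(O)c(O)c4ncccc34)c(-c3cc(O)c(O)c4ncccc34)c2)C1 | target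

**Summary**

Total steps: 18. Longest linear sequence: 12 steps (1, 2, 3, 5, 6, 7, 8, 9, 10, 11, 17, 18).

Steps most likely to fail:

Step 9. The electron-transfer cleavage may be diverted: lithium amide formed in the flask could cause Hofmann elimination or a sigmatropic shift of an ammonium ylide, or the reduction could stop short. The fallback sets out from 8 and closes the ten-membered ring directly. 7-Bromohept-1-ene and excess 3-aminopropan-1-ol should give 3-(hept-6-en-1-ylamino)propan-1-ol F1. Selective N-acylation with 8 (EDC·HCl, HOBt) should give (S)-N-(hept-6-en-1-yl)-N-(3-hydroxypropyl)-2-methylbut-3-enamide F2. Ring-closing metathesis at high dilution (second-generation Grubbs catalyst, toluene, 80 °C) should give (3S)-1-(3-hydroxypropyl)-3-methyl-1-azacyclodec-4-en-2-one F3. Alane reduction of F3 comes back to the route at 17.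

Step 16. The second coupling, next to the first peri-substituted quinoline, may be slow, so that protodeboronation of the boronate and early loss of the N-silyl group stall the sequence at the mono-coupled stage. The fallback sets out from 23 and builds the pyrrole ring instead (Piloty–Robinson synthesis). Suzuki–Miyaura coupling of 23 with (E)-2-(2-ethoxyethenyl)-4,4,5,5-tetramethyl-1,3,2-dioxaborolane (Pd(dppf)Cl2, K2CO3) should give (E)-5-(2-ethoxyethenyl)-7,8-dimethoxyquinoline F4. Aqueous HCl in THF should hydrolyse it to 2-(7,8-dimethoxyquinolin-5-yl)acetaldehyde F5. Hydrazine hydrate (0.5 equiv) should give the azine 1,2-bis[2-(7,8-dimethoxyquinolin-5-yl)ethylidene]hydrazine F6. Heating F6 with ZnCl2 should bring about tautomerization, [3,3] shift, ring closure and loss of ammonia, coming back to the route at 30.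

Step 18. The fourfold ether cleavage may be incomplete, the α-unsubstituted pyrrole may degrade under the strong Lewis acid, and the bis-catechol may oxidize in air during neutralization. The fallback sets out from 23 and exchanges the protecting groups so that the last step is a neutral hydrogenolysis. BBr3 on 23 should give 5-bromoquinoline-7,8-diol F7, and benzylation (BnBr, K2CO3, DMF) 7,8-bis(benzyloxy)-5-bromoquinoline F8. Repeating steps 14, 16 and 17 should give in turn:
- 7,8-bis(benzyloxy)-5-(4,4,5,5-tetramethyl-1,3,2-dioxaborolan-2-yl)quinoline F9;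
- 3,4-bis[7,8-bis(benzyloxy)quinolin-5-yl]-1-(triisopropylsilyl)-1H-pyrrole F10 (coupling with 27);
- 3,4-bis[7,8-bis(benzyloxy)quinolin-5-yl]-1H-pyrrole F11 (after Bu4NF);
- 5,5'-{1-[3-((3S)-3-methylazecan-1-yl)propyl]-1H-pyrrole-3,4-diyl}bis[7,8-bis(benzyloxy)quinoline] F12 (with 19).

Hydrogenolysis of F12 (H2, Pd(OH)2/C, THF/MeOH) comes back to the route at 34.

**Further compounds**

F1 | step 9 | 3-(hept-6-en-1-ylamino)propan-1-ol | C=CCCCCCNCCCO
F2 | step 9 | (S)-N-(hept-6-en-1-yl)-N-(3-hydroxypropyl)-2-methylbut-3-enamide | C=C[C@H](C)C(=O)N(CCCO)CCCCCC=C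
F3 | step 9 | (3S)-1-(3-hydroxypropyl)-3-methyl-1-azacyclodec-4-en-2-one | C[C@H]1C=CCCCCCN(CCCO)C1=O
F4 | step 16 | (E)-5-(2-ethoxyethenyl)-7,8-dimethoxyquinoline | CCO/C=C/c1cc(OC)c(OC)c2ncccc12
F5 | step 16 | 2-(7,8-dimethoxyquinolin-5-yl)acetaldehyde | O=CCc1cc(OC)c(OC)c2ncccc12
F6 | step 16 | 1,2-bis[2-(7,8-dimethoxyquinolin-5-yl)ethylidene]hydrazine | COc1cc(C/C=N/N=C/Cc2cc(OC)c(OC)c3ncccc23)c2cccnc2c1OC
F7 | step 18 | 5-bromoquinoline-7,8-diol | Oc1cc(Br)c2cccnc2c1O
F8 | step 18 | 7,8-bis(benzyloxy)-5-bromoquinoline | Brc1cc(OCc2ccccc2)c(OCc2ccccc2)c2ncccc12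
F9 | step 18 | 7,8-bis(benzyloxy)-5-(4,4,5,5-tetramethyl-1,3,2-dioxaborolan-2-yl)quinoline | CC1(C)OB(c2cc(OCc3ccccc3)c(OCc3ccccc3)c3ncccc23)OC1(C)C
F10 | step 18 | 3,4-bis[7,8-bis(benzyloxy)quinolin-5-yl]-1-(triisopropylsilyl)-1H-pyrrole | CC(C)[Si](C(C)C)(C(C)C)n1cc(-c2cc(OCc3ccccc3)c(OCc3ccccc3)c3ncccc23)c(-c2cc(OCc3ccccc3)c(OCc3ccccc3)c3ncccc23)c1
F11 | step 18 | 3,4-bis[7,8-bis(benzyloxy)quinolin-5-yl]-1H-pyrrole | c1c(-c2cc(OCc3ccccc3)c(OCc3ccccc3)c3ncccc23)c(-c2cc(OCc3ccccc3)c(OCc3ccccc3)c3ncccc23)c[nH]1
F12 | step 18 | 5,5'-{1-[3-((3S)-3-methylazecan-1-yl)propyl]-1H-pyrrole-3,4-diyl}bis[7,8-bis(benzyloxy)quinoline] | C[C@H]1CCCCCCCN(CCCn2cc(-c3cc(OCc5ccccc5)c(OCc5ccccc5)c4ncccc34)c(-c3cc(OCc5ccccc5)c(OCc5ccccc5)c4ncccc34)c2)C1
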